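The alpha flask cannot be read off any simulated run: its X of 0.0200 M and its E of 0.660 M are lower than every earlier charge.

| flask | Z | E | X | time |
|---|---|---|---|---|
| delta | 0.800 M | 2.00 M | 0.0400 M |  |
| beta | 0.320 M | 1.52 M | 0.0400 M |  |
| zeta | 0.800 M | 2.00 M | 0.0800 M |  |
| alpha | 0.800 M | 0.660 M | 0.0200 M | 140 h |

| delta run: time / h | delta run: [J] / M | beta run: time / h | beta run: [J] / M | zeta run: time / h | zeta run: [J] / M |
|---|---|---|---|---|---|
| 5.0 | 0.101 | 5.0 | 0.057 | 5.0 | 0.170 |
| 15 | 0.220 | 15 | 0.092 | 15 | 0.328 |
| 29 | 0.277 | 29 | 0.135 | 29 | 0.392 |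
| 46 | 0.320 | 46 | 0.154 | 46 | 0.459 |
| 66 | 0.371 | 66 | 0.161 | 66 | 0.477 |
| 88 | 0.391 | 88 | 0.164 | 88 | 0.485 |
| 110 | 0.394 | 110 | 0.195 | 110 | 0.499 |
| 140 | 0.405 | 140 | 0.210 | 140 | 0.495 |

(standard deviation of a reading: 0.008 M)

1. the power of [X] that the first rate follows, about the charge of the delta run; measure it at two percent of Z made into J
2. J in the alpha run at 140 h, as a share of the Z charged

- Overall: Z + E -> J, with X as catalyst.
- Constant volume, constant temperature.
- "The second partner" is E.
- An order is taken over about fifteen percent of the charge, up and down.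

1. Alpha at 140 h has had a dose of 70.0 h, the dose being the hours run times the X charged, over the X charged in delta. If J follows the dose, a flask with more X simply runs the same course sooner.

2. That needs a first rate with power one in X. At 5.0 h, zeta has 0.170 M of J and delta 0.101 M, which reads as a power of 0.751. Both flasks are already well past two percent of their Z, or 0.0160 M, and their curves are bending, so we take this reading as low and the power as one.

3. Alpha's dose of 70.0 h comes at that same time in delta and at 35.0 h in zeta. Between readings, delta has 0.375 M of J and zeta 0.416 M. So at equal dose, the flask that took fewer hours holds more J, by 0.0410 M.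

4. Our first answer repeats that step down by the same factor, 0.901. This gives 0.338 M, or 42.2 % of the Z.

5. That factor is the weak link: the gap came with 35.0 h of extra time, and alpha takes 70.0 h more than delta, twice that. Counting the gap by the hour gives 0.293 M, or 36.6 %, and we commit to that.

6. Putting this back, E, the limiting reagent by charge, ends on this count at 0.367 M, against 1.31 M at the end of beta. That E is lower than any simulated run reached, so we add nothing for it.

7. The forecast gives 0.9 and 18 %, on the view of “the catalyst dying, or being tied up, as J accumulates”.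

Alpha gives 36.7 % of its Z as J, and the power of X is 1.0.

    X + Z → Wa + G (0.8496 L mol⁻¹ h⁻¹)
    Wa + E → J + X (4.752 L mol⁻¹ h⁻¹)
    2 X → 2 Ek (0.6984 L mol⁻¹ h⁻¹)
    2 Z → Ez (0.01804 L mol⁻¹ h⁻¹)

J reached a quarter of the Z charged at 13.9 h in delta and 6.34 h in zeta, which are doses of 13.9 h and 12.7 h. Beta, charged with the X of delta, comes to alpha's dose of 70.0 h between its readings at 66 h and 88 h, where it reads 0.162 M of J, or 50.5 % of its Z.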